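**Retrosynthetic overview**
- Target 9 ⇐ 8: the side-chain C–Br bond and the ring double bond come last, from an ene-type bromination of the (E)-2-chloroethylidene ring compound 8.
- 8 ⇐ 6: the only ring is closed by Br+-induced cyclization of (R)-4-acetoxymyrcene 6 (new bond CMe2–CH2 of the diene), with the allyl cation quenched by chloride. This step sets the ring, the ring C–Br centre, the C–Cl bond and the olefin geometry under control of the acetate centre.
- 6 ⇐ 5 + ethylene (enyne metathesis); 5 ⇐ racemic 4 (lipase resolution); 4 ⇐ 4-methylpent-3-enal + ethynylmagnesium bromide, then Ac2O.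
- Ring order: one carbocycle, formed in step 5.

Assumption: the target is read as (1R,5S)-5-bromo-2-[(1S)-1-bromo-2-chloroethyl]-4,4-dimethylcyclohex-2-en-1-yl acetate (ring Br cis to OAc).

**Step 1**
Reactants: 1 4-methylpent-3-en-1-ol
Product: 2 4-methylpent-3-enal
Conditions: PhI(OAc)2 (1.1 equiv), TEMPO (10 mol%), CH2Cl2, 0 °C to rt; NaHCO3 wash, used at once
Reagents that add atoms: none
Why: Oxoammonium (TEMPO/PhI(OAc)2) alcohol oxidation is non-basic and stops at the aldehyde, so the β,γ-double bond is not drawn into conjugation; no stereocentre is formed.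

**Step 2**
Reactants: 2 4-methylpent-3-enal
Product: 4 rac-6-methylhept-5-en-1-yn-3-yl acetate, via bromomagnesium 6-methylhept-5-en-1-yn-3-olate 3 (not isolated)
Conditions: HC≡CMgBr (1.05 equiv), THF, −78 to 0 °C; then Ac2O (1.5 equiv), 0 °C to rt
Reagents that add atoms: ethynylmagnesium bromide, C#C[Mg]Br; acetic anhydride, CC(=O)OC(C)=O
Why: Grignard 1,2-addition of the acetylide followed by O-acylation of the magnesium alkoxide in the same flask gives the racemic propargylic acetate directly.

**Step 3**
Reactants: 4 rac-6-methylhept-5-en-1-yn-3-yl acetate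
Product: 5 (R)-6-methylhept-5-en-1-yn-3-yl acetate
Conditions: Burkholderia cepacia lipase (lipase PS), pH 7 phosphate buffer/acetone 9:1, 25 °C, stopped at about 60% conversion; chromatography
Reagents that add atoms: none
Why: Lipase-catalysed hydrolytic kinetic resolution; by the Kazlauskas rule (ethynyl = medium group, CH2 chain = large group) the enzyme hydrolyses the (S)-acetate and leaves the (R)-acetate, which is the carbinol centre of the target.

**Step 4**
Reactants: 5 (R)-6-methylhept-5-en-1-yn-3-yl acetate
Product: 6 (4R)-7-methyl-3-methylideneocta-1,6-dien-4-yl acetate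
Conditions: second-generation Grubbs catalyst (H2IMes)(PCy3)Cl2Ru=CHPh (5 mol%), ethylene (1 atm), CH2Cl2, rt
Reagents that add atoms: ethylene, C=C
Why: Ethylene–alkyne cross enyne metathesis turns the terminal alkyne into the 2-substituted buta-1,3-diene; propargylic acetates are good substrates, the trisubstituted olefin is inert and the stereocentre is untouched.

**Step 5**
Reactants: 6 (4R)-7-methyl-3-methylideneocta-1,6-dien-4-yl acetate
Product: 8 (1R,5S)-5-bromo-2-[(E)-2-chloroethylidene]-4,4-dimethylcyclohexyl acetate, via acetoxonium bromopentachloroantimonate 7 (not isolated)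
Conditions: Et2SBr·SbCl5Br (BDSB, 1.0 equiv), MeNO2, −25 °C, 10 min; then Et4NCl (3 equiv), −25 to 0 °C
Reagents that add atoms: bromodiethylsulfonium bromopentachloroantimonate, CC[S+](Br)CC.Cl[Sb-](Cl)(Cl)(Cl)(Cl)Br; tetraethylammonium chloride, CC[N+](CC)(CC)CC.[Cl-]
Why: Proposed new method: a bromonium-induced cation–olefin cyclization terminated by a 1,3-diene and chloride, in which Br+ goes to the electron-rich trisubstituted olefin and the diene CH2= terminus attacks the tertiary carbon anti to Br through a chair with Br and the acetate both equatorial (C–O in the plane of the attacking π bond, inside-alkoxy arrangement), which sets the (S)-C–Br centre cis to the (R)-acetate; the allyl cation is held by the neighbouring acetate as 7 and chloride then opens it at the primary terminus, any tertiary chloride re-ionising with acetate help, and allylic 1,3-strain with the equatorial acetate gives the (E)-olefin; the closest known reactions are BDSB bromocyclizations of polyenes and halide capture of the myrcene-type allyl cation.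

**Step 6**
Reactants: 8 (1R,5S)-5-bromo-2-[(E)-2-chloroethylidene]-4,4-dimethylcyclohexyl acetate
Product: 9 (1R,5S)-5-bromo-2-[(1S)-1-bromo-2-chloroethyl]-4,4-dimethylcyclohex-2-en-1-yl acetate
Conditions: 2,4,4,6-tetrabromocyclohexa-2,5-dienone (TBCO, 1.2 equiv), MeNO2, 0 °C to rt, dark
Reagents that add atoms: 2,4,4,6-tetrabromocyclohexa-2,5-dienone, O=C1C(Br)=CC(Br)(Br)C=C1Br
Why: Ene-type electrophilic allylic bromination (bromonium ion, then loss of the neighbouring proton, as in TBCO brominations of trisubstituted olefins): Br+ adds to the exocyclic CH from the face anti to the axial 4-methyl group and the tribromophenoxide of the ion pair removes the axial H at C-3 on that same face (the H at C-1 is deactivated by the geminal acetate), which moves the double bond into the ring and, from the (E)-olefin, gives the (S)-bromide.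

**Compound list**
1 | 4-methylpent-3-en-1-ol | CC(C)=CCCO | starting material
2 | 4-methylpent-3-enal | CC(C)=CCC=O | intermediate
3 | bromomagnesium 6-methylhept-5-en-1-yn-3-olate (racemic, not isolated) | C#CC(CC=C(C)C)O[Mg]Br | intermediate
4 | rac-6-methylhept-5-en-1-yn-3-yl acetate | CC(=O)OC(C#C)CC=C(C)C | intermediate
5 | (R)-6-methylhept-5-en-1-yn-3-yl acetate | CC(=O)O[C@@H](C#C)CC=C(C)C | intermediate
6 | (4R)-7-methyl-3-methylideneocta-1,6-dien-4-yl acetate | CC(=O)O[C@@H](C(=C)C=C)CC=C(C)C | intermediate
7 | (3aR,6S,7aR)-6-bromo-3a-ethenyl-2,5,5-trimethyl-3a,4,5,6,7,7a-hexahydro-1,3-benzodioxol-2-ylium bromopentachloroantimonate (cis-fused acetoxonium salt, not isolated) | C[C+]1O[C@@H]2C[C@H](Br)C(C)(C)C[C@]2(C=C)O1.Cl[Sb-](Cl)(Cl)(Cl)(Cl)Br | intermediate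
8 | (1R,5S)-5-bromo-2-[(E)-2-chloroethylidene]-4,4-dimethylcyclohexyl acetate | CC(=O)O[C@@H]1C[C@H](Br)C(C)(C)C/C1=C\CCl | intermediate
9 | (1R,5S)-5-bromo-2-[(1S)-1-bromo-2-chloroethyl]-4,4-dimethylcyclohex-2-en-1-yl acetate | CC(=O)O[C@@H]1C[C@H](Br)C(C)(C)C=C1[C@H](Br)CCl | target

**Totals**
Total step count: 6. Longest linear sequence: 6 steps (fully linear).

**Three steps most likely to fail**

1. Step 5. Possible failures: the ring closes with low cis/trans selectivity, the allyl cation loses a proton before chloride arrives, or the acetate attacks the bromonium ion. Fallback: set out from 6 and separate ring closure from chloride delivery. N-Bromosuccinimide in (CF3)2CHOH at 0 °C closes the ring with proton loss as the only exit and gives (1R,5S)-5-bromo-2-ethenyl-4,4-dimethylcyclohex-2-en-1-yl acetate F1. 1,4-Addition of HCl (1 equiv, Et2O, −30 °C) to this diene, proton to the ring CH= and chloride to the vinyl terminus, comes back to the route at 8.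

2. Step 6. This is the least secure step. The cation next to the acetate can be captured by it (acetoxonium ion) or take a 1,2-hydride shift from C-1, and the facial selectivity rests on the axial methyl group alone. Fallback: set out from 8 and replace the one-step ene bromination by addition and elimination. N-Bromosuccinimide in aqueous acetone at 0 °C adds Br and OH anti (OH to the tertiary ring carbon) to give (1R,2S,5S)-5-bromo-2-[(1S)-1-bromo-2-chloroethyl]-2-hydroxy-4,4-dimethylcyclohexyl acetate F2. SOCl2/pyridine at 0 °C then removes the axial OH together with the axial H at C-3 (anti elimination) and comes back to the route at 9.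

3. Step 3. The enantioselectivity of the lipase for this 1-alkyn-3-yl acetate may be only moderate, which costs yield or ee. Fallback: set out from 2 and set the centre by catalysis instead of resolution. Me2Zn, trimethylsilylacetylene and the ProPhenol ligand enantiomer that gives the (R)-carbinol add to 2 to give (R)-6-methyl-1-(trimethylsilyl)hept-5-en-1-yn-3-ol F3. K2CO3 in MeOH removes the silyl group to give (R)-6-methylhept-5-en-1-yn-3-ol F4. Ac2O/pyridine then gives 5, where the route is rejoined.

**Further compounds**
F1 | step 5 | (1R,5S)-5-bromo-2-ethenyl-4,4-dimethylcyclohex-2-en-1-yl acetate | CC(=O)O[C@@H]1C[C@H](Br)C(C)(C)C=C1C=C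
F2 | step 6 | (1R,2S,5S)-5-bromo-2-[(1S)-1-bromo-2-chloroethyl]-2-hydroxy-4,4-dimethylcyclohexyl acetate | CC(=O)O[C@@H]1C[C@H](Br)C(C)(C)C[C@@]1(O)[C@H](Br)CCl
F3 | step 3 | (R)-6-methyl-1-(trimethylsilyl)hept-5-en-1-yn-3-ol | O[C@@H](C#C[Si](C)(C)C)CC=C(C)C
F4 | step 3 | (R)-6-methylhept-5-en-1-yn-3-ol | O[C@@H](C#C)CC=C(C)C
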